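(Readings and results were computed with constants of no real substance; the scatter is artificial.)

Each nucleophile that reacts sets free one acid and ends inside one target. That target may then take a second electrophile, so a side product holds two electrophiles but one nucleophile. Counting nucleophile this way tells us how much a flask must spend.

the same everywhere: electrophile 0.080 M
- east: nucleophile 0.080 M; free base 0.17 M; run made earlier
- north: nucleophile 0.080 M; free base 0.36 M; run made earlier
- ochre: nucleophile 0.0800 M; free base 0.240 M; time 6.0 min
- blue: nucleophile 0.0800 M; free base 0.480 M; time 6.0 min

- east (time / min: electrophile / %, target / %): 0.833: 15.9, 73.4; 1.50: 7.4, 74.0; 2.50: 0.9, 79.0; 3.00: 1.6, 78.8; 4.00: 0.4, 76.0; 5.00: 1.0, 78.9; 6.00: 2.1, 79.3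
- north (time / min: electrophile / %, target / %): 0.833: 14.8, 71.8; 1.50: 5.7, 77.8; 2.50: 3.2, 76.5; 3.00: 1.9, 79.0; 4.00: 1.0, 79.3; 5.00: 0, 79.2; 6.00: 0, 78.0

(readings scatter by 1 percentage point)

- in percentages every species weighs as the electrophile in it: one idle adduct or side product counts as two
- for target the idle adduct is counted in
- what may be going on: electrophile + nucleophile -> acid set free + target; nucleophile + acid set free <-> protonated nucleophile; acid set free + free base <-> salt of the base; electrophile + target <-> idle adduct; electrophile + target -> side product; free base <-> dormant form
- in an amount of target, one idle adduct counts as one target

1. part of the electrophile that has reacted at the end, ochre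
2. part of the electrophile that has reacted at the end, blue
3. what raising the concentration of free base from its lowest to its highest value here does to the part of the electrophile that has reacted (changes below 5 percentage points count as none) (it falls / it rises / no change)

The last two target readings of east and north average f = 78.8% of the electrophile charged. The electrophile readings at those times reach at most 2.1%, so we take the rest as side product. Target then costs 0.0631 M of nucleophile and side product 0.00846 M. Their sum is the nucleophile demand D = 0.0715 M, the nucleophile spent, and acid set free, in finishing the electrophile.

D is less than the 0.0800 M of nucleophile charged, so electrophile is the limiting reagent. The rate is first order in electrophile and first order in free nucleophile, so free nucleophile is the concentration to watch. Acid can take it away as protonated nucleophile, but east's 0.17 M of free base is more than D. Indeed, with twice the base, north left 14.8% of electrophile at the first reading against 15.9% in east, a gap within the scatter. Ochre and blue also charge more base than D, so we expect both to follow those runs, whose last readings show 2.1% and 0% of electrophile.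

The forecast says 99% for ochre, 99% for blue and no change, holding that “Doubling the base therefore does nothing to the rate”. Our comparison points the same way.

The flasks give 99.8% for ochre and 99.8% for blue, so the trend is no change.

    electrophile + nucleophile → acid set free + target (k = 1.10 M⁻¹ s⁻¹)
    nucleophile + acid set free ⇌ protonated nucleophile, settled at all times (K = 270 M⁻¹)
    acid set free + free base ⇌ salt of the base, settled at all times (K = 2.50 × 10⁵ M⁻¹)
    electrophile + target ⇌ idle adduct, settled at all times (K = 3.40 M⁻¹)
    electrophile + target → side product (k = 0.0970 M⁻¹ s⁻¹)
    free base ⇌ dormant form (K = 0.320, k = 0.0130 s⁻¹)

D leaves 10.6% of blue's nucleophile, and the flask holds 11% at 6.00 min. A neighbouring flask is blue with 0.032 M of nucleophile. Its charge is less than D, which is twice that charge, so we reckon that nucleophile becomes the limiting reagent. At 6.00 min this flask has 0% of its nucleophile left and 33.3% of its electrophile. Its reacted part is 66.7%, with 14.5% as target and 51.0% as side product.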